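# Synthesis proposal for gambiriin A2 (37) by photo-Wolff benzannulation of ring A

Ring positions follow flavan numbering (O1, C2, C3, C4, C4a, C5–C8, C8a). The chain on C8 is numbered C1′ (diarylmethine), C2′ (carbinol), C3′ (methylene).

## Analysis of the target

Gambiriin A2, compound 37, is a chalcan–flavan dimer: a flavan-3-ol (rings A, B and C) carries at C8 of ring A a 1,3-diaryl-2-hydroxypropyl chain, which is a second flavan-3-ol unit whose pyran ring is open. There are four stereocentres in two vicinal pairs: C2 and C3 of the flavan are (2S,3S), that is 2,3-cis, and the chain is (1′R,2′S). The pairs are separated by the aromatic ring A, so neither can control the other and each must be set absolutely. The molecule has eleven hydroxyls, nine of them phenolic, and is sensitive to air and base. The benzylic C2–O1 bond next to the electron-rich ring B can ionise, which would epimerise C2 out of the less stable cis arrangement, and C1′ is doubly benzylic. The main difficulty is ring A: it is a pentasubstituted phloroglucinol ring in which C6 and C8 are electronically alike, so an electrophilic attachment of the chain would give C6/C8 mixtures and would form C1′ by cation chemistry, and of its three oxygens only the one at C8a may become the ring ether. The strategy rests on the alternating pattern O(C8a)–C(C8)–O(C7)–H(C6)–O(C5)–C(C4a) around ring A, which a vinylketene–siloxyalkyne benzannulation writes atom by atom.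

## Retrosynthetic reasoning

**37 from 36.** All ten O-benzyl groups are removed last by hydrogenolysis. Benzyl ethers survive the organometallic, basic, photochemical and fluoride steps and still leave without acid or base, which the cis-flavan would not tolerate.

**36 from 35 and 34 (O1–C2).** Ring C is opened at O1–C2. The forward reaction is an intramolecular Mitsunobu etherification of the C8a phenol with the C2 alcohol of 35, with inversion, so the open chain must be the (2R,3S) anti-diol derivative. This bond is cut because the C8a hydroxyl is exactly the one that the benzannulation delivers free, while O5 is benzylated and O7 is silylated. The three oxygens of ring A are therefore already differentiated, and only O8a can close a six-membered ring. Compound 35 comes from 34 by removal of the two silyl groups.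

**34 from 29 and 20 (ring A).** Three ring bonds are cut: C8–C8a, C6–C7 and C4a–C8a. Ring A then falls into the diazo enone 29 (C8a, C6, C5, C4a and the whole flavan arm) and the siloxyalkyne 20 (C7, C8 and the whole chalcan). Forward, 29 gives vinylketene 30, which adds to 20 to give cyclobutenone 31; this opens to dienylketene 32 and closes through dienone 33 to phenol 34. The gain is that the chain is placed on C8 by the alkyne polarisation, and all four stereocentres arrive in two enantiopure fragments.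

**20 from 17, 15, 11 and 12.** The C–O bond of the ynol ether is cut back to the terminal alkyne 17 (acetylide oxygenation, O-silylation). The propargylic C1′–C(alkyne) bond is cut next: alkynylalane 14, made from 12, opens the cis-epoxide 11 at the benzylic carbon with inversion to give 15. This sets (1′R) next to the existing (2′S) carbinol.

**11 from 8, and 8 from 4 and 6.** The cis-epoxide is the double-inversion product of the anti-diol 8. The C3′–aryl bond of 8 is cut to the aryl Grignard reagent 7 (from bromide 6, from 5) and the terminal epoxide of 4. The phloroglucinol ring is thus introduced as a nucleophile at a primary carbon, where no regiochemical or stereochemical question arises.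

**29 from 27, 24 and 26.** The diazo group is put on the methyl ketone 27 by diazo transfer. The enol ether double bond (future C4a=C5) is cut by Horner–Wadsworth–Emmons logic into aldehyde 24 and ketophosphonate 26 (from 25). Aldehyde 24 comes from alkene 23, the benzyl ether of 22, which is the product of opening the silylated epoxide 21 with the vinyl Grignard reagent 2.

**21 and 8 from 4, and 4 from 3, 1 and 2.** Both halves descend from one epoxy alcohol, 4. Its benzylic carbinol and oxirane centres become C2/C3 of the flavan in one branch and C1′/C2′ of the chain in the other. Compound 4 comes from the racemic allylic alcohol 3 (from 1 and 2) by Sharpless kinetic resolution, so a single asymmetric step supplies all four stereocentres.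

## Alternatives that were turned down

Alternative 1: aryl C–O coupling at O1–C8a. The disconnection is the O1–C8a bond: the bromo alcohol A2 (C8a–Br, free C2–OH, syn-configured arm) would be cyclised under CuI or Pd(OAc)2 catalysis to the undeca-O-benzyl compound A1.
- For it: the C2–O bond is never broken, so C2 and C3 are set once in the open chain and carried through with retention. On this point it is stronger than the chosen route, which must invert an electron-rich benzylic centre in step 18. A1 also goes to the target by hydrogenolysis alone, without a separate desilylation.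
- Against it: the C8a–Br bond of A2 is flanked by the C8 chain and the C4a chain. Oxidative addition to this di-ortho-substituted, electron-rich aryl bromide would be slow, and the secondary benzylic alkoxide on palladium can undergo β-hydride elimination, which would oxidise the carbinol. Making A2 also means placing two different carbon substituents ortho to the bromine of a ring whose most reactive position is the one between the two alkoxy groups (C6), so the C6/C8 problem returns.
- Comparison: the chosen route needs about the same number of steps and offers in exchange a ring A whose substitution is fixed by construction.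

Alternative 2: epoxide–arene cyclisation at C4–C4a. The disconnection is the C4–C4a bond: acid activation of the terminal epoxide of the aryl glycidyl-type ether A4 would let ring A attack C4 through C4a, giving A3 with the C3 hydroxyl free.
- For it: the C3 hydroxyl emerges already differentiated, which the chosen route cannot do. O1–C2 and both stereocentres are present before the ring closes, and C4a is the only free ortho position.
- Against it: the arene must attack the primary epoxide carbon (6-endo), while attack at the secondary carbon (5-exo closure to a five-membered ring) is the electronically preferred path under acid. The same acid can ionise the benzylic C2–O1 ether next to ring B and epimerise or cleave it. A4 in turn needs the chain on C8 of ring A before the ring closes (C6/C8 again) and an aryl ether formation at the benzylic C2.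
- Comparison: the risk is not removed but moved into the precursor, and the closure itself has a regiochemical risk that the pericyclic ring A formation does not have.

Alternative 3: ortho-quinone methide cycloaddition. The disconnection cuts C3–C4 and O1–C2: the ortho-quinone methide A8, generated from the salicyl alcohol A6, would undergo [4+2] addition with the (Z)-enol acetate A7 and give the 3-O-acetate A5.
- For it: it is the most convergent proposal. Ring C, two bonds and the cis relationship (from the Z geometry, suprafacial addition) come in one step, which is better step economy than the chosen route.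
- Against it: C2 and C3 are both created in the cycloaddition, and the only source of absolute control is the remote chain on C8, so a mixture of diastereomers is expected. The regiochemistry is also not secure, because the polarisation by the acetoxy group of A7 (the carbon remote from oxygen is nucleophilic) opposes the polarisation by its aryl group that the desired orientation needs. A6 again requires a regiodefined pentasubstituted ring A.
- Comparison: the chosen route is longer but brings every stereocentre in from an enantiopure fragment.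

Key step: step 16

## Assumptions and conventions

- Compounds 1, 2, 5, 12 and 25 are taken as purchasable; 1 and 5 are the per-O-benzyl ethers of 3,4-dihydroxybenzaldehyde and of phloroglucinol.
- Metal alkoxides, enolates and phosphonate anions that exist only before work-up are not counted as separate compounds. Carbon–metal reagents made from numbered compounds, and intermediates with a changed skeleton, are numbered.

## Route

Step 1
Reactants: 1 3,4-bis(benzyloxy)benzaldehyde; 2 vinylmagnesium bromide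
Product: 3 rac-1-[3,4-bis(benzyloxy)phenyl]prop-2-en-1-ol
Conditions: CH2=CHMgBr, THF, −78 → 0 °C; aq. NH4Cl
Reagents that add atoms: none
Why: 1,2-addition of a Grignard reagent to a non-enolisable aryl aldehyde; the racemic allylic alcohol is the substrate for the resolution in step 2 and is kept away from acid because it is an electron-rich benzylic and allylic alcohol.

Step 2
Reactants: 3 rac-1-[3,4-bis(benzyloxy)phenyl]prop-2-en-1-ol
Product: 4 (R)-[3,4-bis(benzyloxy)phenyl][(2S)-oxiran-2-yl]methanol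
Conditions: Ti(OiPr)4 (10 mol %), D-(−)-diisopropyl tartrate (15 mol %), t-BuOOH (0.55 equiv), 4 Å molecular sieves, CH2Cl2, −20 °C
Reagents that add atoms: tert-butyl hydroperoxide, CC(C)(C)OO
Why: Sharpless kinetic resolution by asymmetric epoxidation; with the D-tartrate the (S)-alcohol should be epoxidised fast and on the face that gives the erythro (anti) epoxy alcohol, so the carbinol centre is selected by the resolution and the oxirane centre is set by the catalyst, while the (R)-alcohol is left and separated.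

Step 3
Reactants: 5 1,3,5-tris(benzyloxy)benzene
Product: 6 2-bromo-1,3,5-tris(benzyloxy)benzene
Conditions: N-bromosuccinimide (1.0 equiv), CH2Cl2, −78 → 0 °C
Reagents that add atoms: N-bromosuccinimide, O=C1CCC(=O)N1Br
Why: Electrophilic aromatic bromination of a phloroglucinol triether; the three ring positions are equivalent, so only the degree of bromination has to be held, by stoichiometry and low temperature.

Step 4
Reactants: 6 2-bromo-1,3,5-tris(benzyloxy)benzene; 4 (R)-[3,4-bis(benzyloxy)phenyl][(2S)-oxiran-2-yl]methanol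
Product: 8 (1R,2S)-1-[3,4-bis(benzyloxy)phenyl]-3-[2,4,6-tris(benzyloxy)phenyl]propane-1,2-diol, via arylmagnesium bromide 7 (not isolated)
Conditions: 6 (2.5 equiv), Mg, LiCl, THF, 25 °C; CuI (10 mol %), then 4, −30 → 0 °C; aq. NH4Cl
Reagents that add atoms: none
Why: Copper-catalysed opening of a terminal epoxide by an aryl Grignard reagent at the unsubstituted carbon; the first equivalent only deprotonates the hydroxyl, no stereocentre is touched, and 8 keeps the anti-diol configuration of 4.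

Step 5
Reactants: 8 (1R,2S)-1-[3,4-bis(benzyloxy)phenyl]-3-[2,4,6-tris(benzyloxy)phenyl]propane-1,2-diol
Product: 11 (2R,3S)-2-[3,4-bis(benzyloxy)phenyl]-3-[2,4,6-tris(benzyloxy)benzyl]oxirane, via cyclic orthoacetate 9 (not isolated), via chloro acetate 10 (not isolated)
Conditions: MeC(OMe)3, pyridinium p-toluenesulfonate (cat.), CH2Cl2, 25 °C; Me3SiCl, 0 → 25 °C; K2CO3, MeOH, 25 °C
Reagents that add atoms: none
Why: Kolb–Sharpless conversion of a 1,2-diol into an epoxide; chloride opens the acetoxonium ion at the benzylic carbon with inversion and the freed neighbouring alkoxide displaces chloride with a second inversion, so both C–O configurations of the anti-diol are kept and the cis-epoxide should result. The chloro acetate is carried on at once and cold, so that the electron-rich benzylic chloride has little time to ionise.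

Step 6
Reactants: 11 (2R,3S)-2-[3,4-bis(benzyloxy)phenyl]-3-[2,4,6-tris(benzyloxy)benzyl]oxirane; 12 ethynyl(trimethyl)silane
Product: 15 (2S,3R)-3-[3,4-bis(benzyloxy)phenyl]-1-[2,4,6-tris(benzyloxy)phenyl]-5-(trimethylsilyl)pent-4-yn-2-ol, via lithium silylacetylide 13 (not isolated), via alkynylalane 14 (not isolated)
Conditions: 12, n-BuLi, toluene, 0 °C; Et2AlCl, 0 °C; then 11, 0 → 25 °C; aq. potassium sodium tartrate
Reagents that add atoms: none
Why: Opening of an aryl epoxide by a diethyl(alkynyl)alane; aluminium activates the oxirane oxygen and a second alane delivers the alkynyl group to the benzylic carbon from the rear, so the propargylic centre forms with inversion and ends (R) next to the untouched (S)-carbinol.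

Step 7
Reactants: 15 (2S,3R)-3-[3,4-bis(benzyloxy)phenyl]-1-[2,4,6-tris(benzyloxy)phenyl]-5-(trimethylsilyl)pent-4-yn-2-ol
Product: 17 1,3,5-tris(benzyloxy)-2-{(2S,3S)-2-(benzyloxy)-3-[3,4-bis(benzyloxy)phenyl]pent-4-yn-1-yl}benzene, via benzylated silylalkyne 16 (not isolated)
Conditions: KN(SiMe3)2 (1.05 equiv), BnBr, THF, −78 → 0 °C; then K2CO3, MeOH, 25 °C
Reagents that add atoms: benzyl bromide, BrCc1ccccc1
Why: Williamson etherification under basic conditions (an acid-promoted benzylation would C-benzylate the phloroglucinol ring), then methanolysis of the alkynyl C–Si bond; neither stage touches a stereocentre, and the descriptor at C3 changes only because the priorities change.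

Step 8
Reactants: 17 1,3,5-tris(benzyloxy)-2-{(2S,3S)-2-(benzyloxy)-3-[3,4-bis(benzyloxy)phenyl]pent-4-yn-1-yl}benzene
Product: 20 {[(3R,4S)-4-(benzyloxy)-3-[3,4-bis(benzyloxy)phenyl]-5-[2,4,6-tris(benzyloxy)phenyl]pent-1-yn-1-yl]oxy}tri(propan-2-yl)silane, via lithium acetylide 18 (not isolated), via lithium ynolate 19 (not isolated)
Conditions: LiN(SiMe3)2, THF, −78 °C; LiOOt-Bu (from t-BuOOH and LiN(SiMe3)2), −78 → 0 °C; i-Pr3SiOTf, −78 → 0 °C
Reagents that add atoms: tert-butyl hydroperoxide, CC(C)(C)OO; triisopropylsilyl trifluoromethanesulfonate, CC(C)[Si](C(C)C)(C(C)C)OS(=O)(=O)C(F)(F)F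
Why: Julia oxygenation of a lithium acetylide with lithium tert-butyl peroxide gives the lithium ynolate, which the bulky silyl triflate traps on oxygen as the triisopropylsilyl ynol ether; the terminal C–H is by far the most acidic site, so the propargylic stereocentre should not be deprotonated.

Step 9
Reactants: 4 (R)-[3,4-bis(benzyloxy)phenyl][(2S)-oxiran-2-yl]methanol
Product: 21 tert-butyl{(R)-[3,4-bis(benzyloxy)phenyl][(2S)-oxiran-2-yl]methoxy}dimethylsilane
Conditions: t-BuMe2SiCl, imidazole, DMF, 0 → 25 °C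
Reagents that add atoms: tert-butyldimethylsilyl chloride, CC(C)(C)[Si](C)(C)Cl
Why: Silylation of the benzylic hydroxyl under weakly basic conditions that do not trigger Payne rearrangement; this silyl ether is later the only group removed at the C2 oxygen before ring closure.

Step 10
Reactants: 21 tert-butyl{(R)-[3,4-bis(benzyloxy)phenyl][(2S)-oxiran-2-yl]methoxy}dimethylsilane; 2 vinylmagnesium bromide
Product: 22 (1R,2S)-1-[3,4-bis(benzyloxy)phenyl]-1-{[tert-butyl(dimethyl)silyl]oxy}pent-4-en-2-ol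
Conditions: CH2=CHMgBr, CuI (10 mol %), THF, −40 → −10 °C; aq. NH4Cl
Reagents that add atoms: none
Why: Copper-catalysed Grignard opening of the terminal epoxide at CH2 without touching either stereocentre; the low temperature keeps the magnesium alkoxide from taking over the neighbouring silyl group.

Step 11
Reactants: 22 (1R,2S)-1-[3,4-bis(benzyloxy)phenyl]-1-{[tert-butyl(dimethyl)silyl]oxy}pent-4-en-2-ol
Product: 23 {[(1R,2S)-2-(benzyloxy)-1-[3,4-bis(benzyloxy)phenyl]pent-4-en-1-yl]oxy}(tert-butyl)dimethylsilane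
Conditions: 2-benzyloxy-1-methylpyridinium triflate, MgO, PhCF3, 85 °C
Reagents that add atoms: 2-benzyloxy-1-methylpyridinium trifluoromethanesulfonate, C[n+]1ccccc1OCc1ccccc1.[O-]S(=O)(=O)C(F)(F)F
Why: Dudley benzylation under neutral conditions; no alkoxide is formed, so the 1,2-silyl shift that a Williamson benzylation of this β-silyloxy alcohol would cause cannot occur.

Step 12
Reactants: 23 {[(1R,2S)-2-(benzyloxy)-1-[3,4-bis(benzyloxy)phenyl]pent-4-en-1-yl]oxy}(tert-butyl)dimethylsilane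
Product: 24 (3S,4R)-3-(benzyloxy)-4-[3,4-bis(benzyloxy)phenyl]-4-{[tert-butyl(dimethyl)silyl]oxy}butanal
Conditions: OsO4 (2 mol %), NaIO4, 2,6-lutidine, dioxane/H2O, 25 °C
Reagents that add atoms: sodium periodate, [Na+].[O-]I(=O)(=O)=O
Why: Lemieux–Johnson cleavage of the terminal alkene, chosen over ozone because it spares the electron-rich arenes; the lutidine buffer should keep the β-benzyloxy aldehyde from eliminating.

Step 13
Reactants: 25 dimethyl (1-diazo-2-oxopropyl)phosphonate
Product: 26 dimethyl [1-(benzyloxy)-2-oxopropyl]phosphonate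
Conditions: BnOH (1.2 equiv), Rh2(OAc)4 (1 mol %), CH2Cl2, 40 °C
Reagents that add atoms: benzyl alcohol, OCc1ccccc1
Why: Rhodium carbenoid O–H insertion of an α-diazo-β-ketophosphonate into an alcohol; the product carries the future C5 with its benzylated oxygen, the future C8a carbonyl and the methyl group that becomes C6.

Step 14
Reactants: 24 (3S,4R)-3-(benzyloxy)-4-[3,4-bis(benzyloxy)phenyl]-4-{[tert-butyl(dimethyl)silyl]oxy}butanal; 26 dimethyl [1-(benzyloxy)-2-oxopropyl]phosphonate
Product: 27 (3Z,6S,7R)-3,6-bis(benzyloxy)-7-[3,4-bis(benzyloxy)phenyl]-7-{[tert-butyl(dimethyl)silyl]oxy}hept-3-en-2-one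
Conditions: 26, Ba(OH)2, THF, 25 °C; then 24, THF/H2O (40:1), 0 → 25 °C
Reagents that add atoms: none
Why: Horner–Wadsworth–Emmons olefination with a ketophosphonate under the mild barium hydroxide protocol, which tolerates β-alkoxy aldehydes; the α-alkoxy phosphonate should give mainly the (Z)-enol ether (chain trans to the acetyl group), and this geometry is lost anyway when ring A forms.

Step 15
Reactants: 27 (3Z,6S,7R)-3,6-bis(benzyloxy)-7-[3,4-bis(benzyloxy)phenyl]-7-{[tert-butyl(dimethyl)silyl]oxy}hept-3-en-2-one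
Product: 29 (3Z,6S,7R)-3,6-bis(benzyloxy)-7-[3,4-bis(benzyloxy)phenyl]-7-{[tert-butyl(dimethyl)silyl]oxy}-1-diazohept-3-en-2-one, via trifluoroacetyl diketone 28 (not isolated)
Conditions: LiN(SiMe3)2, THF, −78 °C; CF3CO2CH2CF3, −78 °C; then MeSO2N3, Et3N, H2O (1 equiv), MeCN, 25 °C
Reagents that add atoms: methanesulfonyl azide, CS(=O)(=O)N=[N+]=[N-]
Why: Detrifluoroacetylative diazo transfer (Danheiser diazo transfer); kinetic deprotonation of the methyl ketone and trifluoroacetylation give an activated 1,3-diketone that accepts the diazo group and loses the trifluoroacetyl group, which avoids acylating diazomethane with an unsaturated acid chloride.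

Step 16
Reactants: 29 (3Z,6S,7R)-3,6-bis(benzyloxy)-7-[3,4-bis(benzyloxy)phenyl]-7-{[tert-butyl(dimethyl)silyl]oxy}-1-diazohept-3-en-2-one; 20 {[(3R,4S)-4-(benzyloxy)-3-[3,4-bis(benzyloxy)phenyl]-5-[2,4,6-tris(benzyloxy)phenyl]pent-1-yn-1-yl]oxy}tri(propan-2-yl)silane
Product: 34 3-(benzyloxy)-2-{(2S,3R)-2-(benzyloxy)-3-[3,4-bis(benzyloxy)phenyl]-3-[(tert-butyldimethylsilyl)oxy]propyl}-6-{(1R,2S)-2-(benzyloxy)-1-[3,4-bis(benzyloxy)phenyl]-3-[2,4,6-tris(benzyloxy)phenyl]propyl}-5-[(triisopropylsilyl)oxy]phenol, via vinylketene 30 (not isolated), via vinylcyclobutenone 31 (not isolated), via dienylketene 32 (not isolated), via cyclohexadienone 33 (not isolated)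
Conditions: 29 (1.0 equiv), 20 (1.2 equiv), ClCH2CH2Cl (degassed), hν 350 nm (Pyrex), 25 °C; then 80 °C, dark
Reagents that add atoms: none
Why: Light of 350 nm is absorbed by the diazo enone and not by the benzyloxyarenes; N2 is lost and the 1-benzyloxyalkenyl group shifts (photochemical Wolff rearrangement) to give vinylketene 30. The siloxyalkyne 20 adds [2+2] to the ketene C=C bond: its carbon remote from oxygen, which carries the chain, is the nucleophilic end and bonds to the ketene carbonyl carbon (C8–C8a), while the oxygen-bearing carbon bonds to the former diazo carbon (C7–C6), giving 4-vinylcyclobutenone 31. On warming, 31 opens by a four-electron conrotatory electrocyclic reaction to dienylketene 32, which closes ring A by a six-electron disrotatory electrocyclisation (C4a–C8a) to dienone 33, and enolisation gives phenol 34. The closest known reaction type is the Danheiser benzannulation in its photo-Wolff form with siloxyalkynes, which gives resorcinol monosilyl ethers. Ring A is therefore closed as a carbocycle by a pericyclic step and not by substitution on an existing arene. No lasting stereocentre is formed, since the sp3 carbons of 31 and 33 become aromatic, and the four existing stereocentres are not at reacting atoms and meet neither acid nor base. The selectivity needed is the regiochemistry of the [2+2] step, which the polarisation of the ynol silyl ether secures; the (Z)-geometry of 29 puts the CH2 chain outward at the triene terminus so the ring closure is not slowed. The outcome is a free hydroxyl at C8a, a silyl ether at C7, a benzyl ether at C5 and the chain on C8, so no choice between C6 and C8 has to be made.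

Step 17
Reactants: 34 3-(benzyloxy)-2-{(2S,3R)-2-(benzyloxy)-3-[3,4-bis(benzyloxy)phenyl]-3-[(tert-butyldimethylsilyl)oxy]propyl}-6-{(1R,2S)-2-(benzyloxy)-1-[3,4-bis(benzyloxy)phenyl]-3-[2,4,6-tris(benzyloxy)phenyl]propyl}-5-[(triisopropylsilyl)oxy]phenol
Product: 35 5-(benzyloxy)-4-{(2S,3R)-2-(benzyloxy)-3-[3,4-bis(benzyloxy)phenyl]-3-hydroxypropyl}-2-{(1R,2S)-2-(benzyloxy)-1-[3,4-bis(benzyloxy)phenyl]-3-[2,4,6-tris(benzyloxy)phenyl]propyl}benzene-1,3-diol
Conditions: Bu4NF, AcOH, THF, 0 → 25 °C, argon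
Reagents that add atoms: none
Why: Fluoride cleaves the aryl triisopropylsilyl ether and the benzylic tert-butyldimethylsilyl ether; the acetic acid buffer and the exclusion of air protect the electron-rich resorcinol, and benzyl ethers and stereocentres are not touched.

Step 18
Reactants: 35 5-(benzyloxy)-4-{(2S,3R)-2-(benzyloxy)-3-[3,4-bis(benzyloxy)phenyl]-3-hydroxypropyl}-2-{(1R,2S)-2-(benzyloxy)-1-[3,4-bis(benzyloxy)phenyl]-3-[2,4,6-tris(benzyloxy)phenyl]propyl}benzene-1,3-diol
Product: 36 (2S,3S)-3,5-bis(benzyloxy)-2-[3,4-bis(benzyloxy)phenyl]-8-{(1R,2S)-2-(benzyloxy)-1-[3,4-bis(benzyloxy)phenyl]-3-[2,4,6-tris(benzyloxy)phenyl]propyl}chroman-7-ol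
Conditions: PPh3, diisopropyl azodicarboxylate, toluene, 0 °C, high dilution
Reagents that add atoms: none
Why: Intramolecular Mitsunobu etherification (6-exo-tet); the C2 hydroxyl is activated as the oxyphosphonium ion and displaced by the C8a phenoxide with inversion, turning (2R) into (2S) and giving the 2,3-cis pyran. The C7 phenol cannot reach C2, and the only other ortho oxygen (O5) is benzylated.

Step 19
Reactants: 36 (2S,3S)-3,5-bis(benzyloxy)-2-[3,4-bis(benzyloxy)phenyl]-8-{(1R,2S)-2-(benzyloxy)-1-[3,4-bis(benzyloxy)phenyl]-3-[2,4,6-tris(benzyloxy)phenyl]propyl}chroman-7-ol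
Product: 37 gambiriin A2, (2S,3S)-8-[(1R,2S)-1-(3,4-dihydroxyphenyl)-2-hydroxy-3-(2,4,6-trihydroxyphenyl)propyl]-2-(3,4-dihydroxyphenyl)chromane-3,5,7-triol
Conditions: H2 (1 atm), Pd(OH)2/C, THF/MeOH, 25 °C
Reagents that add atoms: none
Why: Hydrogenolysis of the ten O-benzyl groups; the C2–O1 bond of flavan-3-ols and the diarylmethine C–C bonds are expected to survive, as in the debenzylation of benzylated catechins, and no acid or base is present that could epimerise C2.

## Compound list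

1 | 3,4-bis(benzyloxy)benzaldehyde | O=Cc1ccc(OCc2ccccc2)c(OCc2ccccc2)c1 | starting material
2 | vinylmagnesium bromide | C=C[Mg]Br | starting material
3 | rac-1-[3,4-bis(benzyloxy)phenyl]prop-2-en-1-ol | C=CC(O)c1ccc(OCc2ccccc2)c(OCc2ccccc2)c1 | intermediate
4 | (R)-[3,4-bis(benzyloxy)phenyl][(2S)-oxiran-2-yl]methanol | O[C@H](c1ccc(OCc2ccccc2)c(OCc2ccccc2)c1)[C@@H]1CO1 | intermediate
5 | 1,3,5-tris(benzyloxy)benzene | c1(OCc2ccccc2)cc(OCc2ccccc2)cc(OCc2ccccc2)c1 | starting material
6 | 2-bromo-1,3,5-tris(benzyloxy)benzene | Brc1c(OCc2ccccc2)cc(OCc2ccccc2)cc1OCc1ccccc1 | intermediate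
7 | [2,4,6-tris(benzyloxy)phenyl]magnesium bromide | Br[Mg]c1c(OCc2ccccc2)cc(OCc2ccccc2)cc1OCc1ccccc1 | intermediate
8 | (1R,2S)-1-[3,4-bis(benzyloxy)phenyl]-3-[2,4,6-tris(benzyloxy)phenyl]propane-1,2-diol | O[C@H](c1ccc(OCc2ccccc2)c(OCc2ccccc2)c1)[C@@H](O)Cc1c(OCc2ccccc2)cc(OCc2ccccc2)cc1OCc1ccccc1 | intermediate
9 | (4R,5S)-4-[3,4-bis(benzyloxy)phenyl]-2-methoxy-2-methyl-5-[2,4,6-tris(benzyloxy)benzyl]-1,3-dioxolane (both epimers at the orthoester carbon) | COC1(C)O[C@H](c2ccc(OCc3ccccc3)c(OCc3ccccc3)c2)[C@H](Cc2c(OCc3ccccc3)cc(OCc3ccccc3)cc2OCc2ccccc2)O1 | intermediate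
10 | (1S,2S)-1-[3,4-bis(benzyloxy)phenyl]-1-chloro-3-[2,4,6-tris(benzyloxy)phenyl]propan-2-yl acetate | Cl[C@@H](c1ccc(OCc2ccccc2)c(OCc2ccccc2)c1)[C@@H](OC(C)=O)Cc1c(OCc2ccccc2)cc(OCc2ccccc2)cc1OCc1ccccc1 | intermediate
11 | (2R,3S)-2-[3,4-bis(benzyloxy)phenyl]-3-[2,4,6-tris(benzyloxy)benzyl]oxirane (cis) | C(c1c(OCc2ccccc2)cc(OCc2ccccc2)cc1OCc1ccccc1)[C@@H]1O[C@@H]1c1ccc(OCc2ccccc2)c(OCc2ccccc2)c1 | intermediate
12 | ethynyl(trimethyl)silane | C#C[Si](C)(C)C | starting material
13 | lithium (trimethylsilyl)acetylide | [Li]C#C[Si](C)(C)C | intermediate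
14 | diethyl[(trimethylsilyl)ethynyl]aluminium | CC[Al](CC)C#C[Si](C)(C)C | intermediate
15 | (2S,3R)-3-[3,4-bis(benzyloxy)phenyl]-1-[2,4,6-tris(benzyloxy)phenyl]-5-(trimethylsilyl)pent-4-yn-2-ol | O(Cc1ccccc1)c1cc(OCc2ccccc2)c(C[C@H](O)[C@H](c2ccc(OCc3ccccc3)c(OCc3ccccc3)c2)C#C[Si](C)(C)C)c(OCc2ccccc2)c1 | intermediate
16 | {(3R,4S)-4-(benzyloxy)-3-[3,4-bis(benzyloxy)phenyl]-5-[2,4,6-tris(benzyloxy)phenyl]pent-1-yn-1-yl}(trimethyl)silane | O(Cc1ccccc1)c1cc(OCc2ccccc2)c(C[C@H](OCc2ccccc2)[C@H](c2ccc(OCc3ccccc3)c(OCc3ccccc3)c2)C#C[Si](C)(C)C)c(OCc2ccccc2)c1 | intermediate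
17 | 1,3,5-tris(benzyloxy)-2-{(2S,3S)-2-(benzyloxy)-3-[3,4-bis(benzyloxy)phenyl]pent-4-yn-1-yl}benzene | O(Cc1ccccc1)c1cc(OCc2ccccc2)c(C[C@H](OCc2ccccc2)[C@H](c2ccc(OCc3ccccc3)c(OCc3ccccc3)c2)C#C)c(OCc2ccccc2)c1 | intermediate
18 | lithium acetylide of 17 (lithium in place of the alkyne hydrogen; both stereocentres as in 17) | O(Cc1ccccc1)c1cc(OCc2ccccc2)c(C[C@H](OCc2ccccc2)[C@H](c2ccc(OCc3ccccc3)c(OCc3ccccc3)c2)C#C[Li])c(OCc2ccccc2)c1 | intermediate
19 | lithium (3R,4S)-4-(benzyloxy)-3-[3,4-bis(benzyloxy)phenyl]-5-[2,4,6-tris(benzyloxy)phenyl]pent-1-yn-1-olate | O(Cc1ccccc1)c1cc(OCc2ccccc2)c(C[C@H](OCc2ccccc2)[C@H](c2ccc(OCc3ccccc3)c(OCc3ccccc3)c2)C#CO[Li])c(OCc2ccccc2)c1 | intermediate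
20 | {[(3R,4S)-4-(benzyloxy)-3-[3,4-bis(benzyloxy)phenyl]-5-[2,4,6-tris(benzyloxy)phenyl]pent-1-yn-1-yl]oxy}tri(propan-2-yl)silane | O(Cc1ccccc1)c1cc(OCc2ccccc2)c(C[C@H](OCc2ccccc2)[C@H](c2ccc(OCc3ccccc3)c(OCc3ccccc3)c2)C#CO[Si](C(C)C)(C(C)C)C(C)C)c(OCc2ccccc2)c1 | intermediate
21 | tert-butyl{(R)-[3,4-bis(benzyloxy)phenyl][(2S)-oxiran-2-yl]methoxy}dimethylsilane | CC(C)(C)[Si](C)(C)O[C@H](c1ccc(OCc2ccccc2)c(OCc2ccccc2)c1)[C@@H]1CO1 | intermediate
22 | (1R,2S)-1-[3,4-bis(benzyloxy)phenyl]-1-{[tert-butyl(dimethyl)silyl]oxy}pent-4-en-2-ol | CC(C)(C)[Si](C)(C)O[C@H](c1ccc(OCc2ccccc2)c(OCc2ccccc2)c1)[C@@H](O)CC=C | intermediate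
23 | {[(1R,2S)-2-(benzyloxy)-1-[3,4-bis(benzyloxy)phenyl]pent-4-en-1-yl]oxy}(tert-butyl)dimethylsilane | CC(C)(C)[Si](C)(C)O[C@H](c1ccc(OCc2ccccc2)c(OCc2ccccc2)c1)[C@@H](OCc1ccccc1)CC=C | intermediate
24 | (3S,4R)-3-(benzyloxy)-4-[3,4-bis(benzyloxy)phenyl]-4-{[tert-butyl(dimethyl)silyl]oxy}butanal | CC(C)(C)[Si](C)(C)O[C@H](c1ccc(OCc2ccccc2)c(OCc2ccccc2)c1)[C@@H](OCc1ccccc1)CC=O | intermediate
25 | dimethyl (1-diazo-2-oxopropyl)phosphonate | COP(=O)(OC)C(=[N+]=[N-])C(C)=O | starting material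
26 | dimethyl [1-(benzyloxy)-2-oxopropyl]phosphonate (racemic) | COP(=O)(OC)C(OCc1ccccc1)C(C)=O | intermediate
27 | (3Z,6S,7R)-3,6-bis(benzyloxy)-7-[3,4-bis(benzyloxy)phenyl]-7-{[tert-butyl(dimethyl)silyl]oxy}hept-3-en-2-one | CC(=O)/C(OCc1ccccc1)=C/C[C@H](OCc1ccccc1)[C@H](O[Si](C)(C)C(C)(C)C)c1ccc(OCc2ccccc2)c(OCc2ccccc2)c1 | intermediate
28 | (5Z,8S,9R)-5,8-bis(benzyloxy)-9-[3,4-bis(benzyloxy)phenyl]-9-{[tert-butyl(dimethyl)silyl]oxy}-1,1,1-trifluoronon-5-ene-2,4-dione | FC(F)(F)C(=O)CC(=O)/C(OCc1ccccc1)=C/C[C@H](OCc1ccccc1)[C@H](O[Si](C)(C)C(C)(C)C)c1ccc(OCc2ccccc2)c(OCc2ccccc2)c1 | intermediate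
29 | (3Z,6S,7R)-3,6-bis(benzyloxy)-7-[3,4-bis(benzyloxy)phenyl]-7-{[tert-butyl(dimethyl)silyl]oxy}-1-diazohept-3-en-2-one | [N-]=[N+]=CC(=O)/C(OCc1ccccc1)=C/C[C@H](OCc1ccccc1)[C@H](O[Si](C)(C)C(C)(C)C)c1ccc(OCc2ccccc2)c(OCc2ccccc2)c1 | intermediate
30 | (3Z,6S,7R)-3,6-bis(benzyloxy)-7-[3,4-bis(benzyloxy)phenyl]-7-{[tert-butyl(dimethyl)silyl]oxy}hepta-1,3-dien-1-one (vinylketene) | O=C=C/C(OCc1ccccc1)=C/C[C@H](OCc1ccccc1)[C@H](O[Si](C)(C)C(C)(C)C)c1ccc(OCc2ccccc2)c(OCc2ccccc2)c1 | intermediate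
31 | 4-vinylcyclobutenone: cyclobut-2-en-1-one with the (1R,2S)-2-(benzyloxy)-1-[3,4-bis(benzyloxy)phenyl]-3-[2,4,6-tris(benzyloxy)phenyl]propyl group at C2, the triisopropylsilyloxy group at C3 and the (1Z,4S,5R)-1,4-bis(benzyloxy)-5-[3,4-bis(benzyloxy)phenyl]-5-[(tert-butyldimethylsilyl)oxy]pent-1-en-1-yl group at C4 (either C4 epimer) | O(Cc1ccccc1)c1cc(OCc2ccccc2)c(C[C@H](OCc2ccccc2)[C@H](c2ccc(OCc3ccccc3)c(OCc3ccccc3)c2)C2=C(O[Si](C(C)C)(C(C)C)C(C)C)C(/C(OCc3ccccc3)=C/C[C@H](OCc3ccccc3)[C@H](O[Si](C)(C)C(C)(C)C)c3ccc(OCc4ccccc4)c(OCc4ccccc4)c3)C2=O)c(OCc2ccccc2)c1 | intermediate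
32 | dienylketene: (3E,5Z,8S,9R)-5,8-bis(benzyloxy)-9-[3,4-bis(benzyloxy)phenyl]-9-[(tert-butyldimethylsilyl)oxy]-3-[(triisopropylsilyl)oxy]nona-1,3,5-trien-1-one carrying the (1R,2S)-chain of 31 at C2 | O(Cc1ccccc1)c1cc(OCc2ccccc2)c(C[C@H](OCc2ccccc2)[C@H](c2ccc(OCc3ccccc3)c(OCc3ccccc3)c2)C(=C=O)/C(O[Si](C(C)C)(C(C)C)C(C)C)=C\C(OCc2ccccc2)=C\C[C@H](OCc2ccccc2)[C@H](O[Si](C)(C)C(C)(C)C)c2ccc(OCc3ccccc3)c(OCc3ccccc3)c2)c(OCc2ccccc2)c1 | intermediate
33 | cyclohexa-2,4-dien-1-one tautomer of 34 (sp3 carbon at the position that becomes C4a, either epimer) | O(Cc1ccccc1)c1cc(OCc2ccccc2)c(C[C@H](OCc2ccccc2)[C@H](c2ccc(OCc3ccccc3)c(OCc3ccccc3)c2)C2=C(O[Si](C(C)C)(C(C)C)C(C)C)C=C(OCc3ccccc3)C(C[C@H](OCc3ccccc3)[C@H](O[Si](C)(C)C(C)(C)C)c3ccc(OCc4ccccc4)c(OCc4ccccc4)c3)C2=O)c(OCc2ccccc2)c1 | intermediate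
34 | 3-(benzyloxy)-2-{(2S,3R)-2-(benzyloxy)-3-[3,4-bis(benzyloxy)phenyl]-3-[(tert-butyldimethylsilyl)oxy]propyl}-6-{(1R,2S)-2-(benzyloxy)-1-[3,4-bis(benzyloxy)phenyl]-3-[2,4,6-tris(benzyloxy)phenyl]propyl}-5-[(triisopropylsilyl)oxy]phenol | O(Cc1ccccc1)c1cc(OCc2ccccc2)c(C[C@H](OCc2ccccc2)[C@H](c2ccc(OCc3ccccc3)c(OCc3ccccc3)c2)c2c(O[Si](C(C)C)(C(C)C)C(C)C)cc(OCc3ccccc3)c(C[C@H](OCc3ccccc3)[C@H](O[Si](C)(C)C(C)(C)C)c3ccc(OCc4ccccc4)c(OCc4ccccc4)c3)c2O)c(OCc2ccccc2)c1 | intermediate
35 | 5-(benzyloxy)-4-{(2S,3R)-2-(benzyloxy)-3-[3,4-bis(benzyloxy)phenyl]-3-hydroxypropyl}-2-{(1R,2S)-2-(benzyloxy)-1-[3,4-bis(benzyloxy)phenyl]-3-[2,4,6-tris(benzyloxy)phenyl]propyl}benzene-1,3-diol | O(Cc1ccccc1)c1cc(OCc2ccccc2)c(C[C@H](OCc2ccccc2)[C@H](c2ccc(OCc3ccccc3)c(OCc3ccccc3)c2)c2c(O)cc(OCc3ccccc3)c(C[C@H](OCc3ccccc3)[C@H](O)c3ccc(OCc4ccccc4)c(OCc4ccccc4)c3)c2O)c(OCc2ccccc2)c1 | intermediate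
36 | (2S,3S)-3,5-bis(benzyloxy)-2-[3,4-bis(benzyloxy)phenyl]-8-{(1R,2S)-2-(benzyloxy)-1-[3,4-bis(benzyloxy)phenyl]-3-[2,4,6-tris(benzyloxy)phenyl]propyl}chroman-7-ol | O(Cc1ccccc1)c1cc(OCc2ccccc2)c(C[C@H](OCc2ccccc2)[C@H](c2ccc(OCc3ccccc3)c(OCc3ccccc3)c2)c2c(O)cc(OCc3ccccc3)c3c2O[C@@H](c2ccc(OCc4ccccc4)c(OCc4ccccc4)c2)[C@@H](OCc2ccccc2)C3)c(OCc2ccccc2)c1 | intermediate
37 | gambiriin A2, (2S,3S)-8-[(1R,2S)-1-(3,4-dihydroxyphenyl)-2-hydroxy-3-(2,4,6-trihydroxyphenyl)propyl]-2-(3,4-dihydroxyphenyl)chromane-3,5,7-triol | Oc1cc(O)c(C[C@H](O)[C@H](c2ccc(O)c(O)c2)c2c(O)cc(O)c3c2O[C@@H](c2ccc(O)c(O)c2)[C@@H](O)C3)c(O)c1 | target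

## Step count and least certain steps

Total step count: 19.
Longest linear sequence: 12 steps (steps 1, 2, 9, 10, 11, 12, 14, 15, 16, 17, 18, 19).

**Step 16 (key step).** The most likely failure is that vinylketene 30 is consumed faster by dimerisation, by acylation of the product phenol or by carbene-type insertion into the neighbouring benzyloxy CH2 than by the [2+2] addition. The alkyne 20 is branched at the propargylic carbon and is too valuable to use in large excess, and the many arenes compete for light.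

Fallback: the same vinylketene is released slowly and in the dark from a cyclobutenone, so that photolysis is replaced by a thermal entry. The sequence sets out from 23 and comes back to the route at 34. Hydroboration of 23 with 9-borabicyclo[3.3.1]nonane and oxidation (NaOH, H2O2) should give the primary alcohol (4S,5R)-4-(benzyloxy)-5-[3,4-bis(benzyloxy)phenyl]-5-{[tert-butyl(dimethyl)silyl]oxy}pentan-1-ol F1 as the anti-Markovnikov product. Oxidation of F1 with 2,2,6,6-tetramethylpiperidin-1-oxyl and PhI(OAc)2 in MeCN/H2O gives (4S,5R)-4-(benzyloxy)-5-[3,4-bis(benzyloxy)phenyl]-5-{[tert-butyl(dimethyl)silyl]oxy}pentanoic acid F2 without touching the silyl ether. The acid F2 is then converted with oxalyl chloride into (4S,5R)-4-(benzyloxy)-5-[3,4-bis(benzyloxy)phenyl]-5-{[tert-butyl(dimethyl)silyl]oxy}pentanoyl chloride F3 for ketene generation. When F3 is treated with Et3N in the presence of freshly prepared (benzyloxy)ethyne F4 at low temperature, the alkylketene (4S,5R)-4-(benzyloxy)-5-[3,4-bis(benzyloxy)phenyl]-5-{[tert-butyl(dimethyl)silyl]oxy}pent-1-en-1-one F5 forms in the flask. The ketene F5 is trapped by F4 in a [2+2] addition as 3-(benzyloxy)-4-{(2S,3R)-2-(benzyloxy)-3-[3,4-bis(benzyloxy)phenyl]-3-{[tert-butyl(dimethyl)silyl]oxy}propyl}cyclobut-2-en-1-one F6 with the benzyloxy group at C3. Heating F6 with 20 in toluene at 110 °C (thermal form of the Danheiser benzannulation) opens F6 reversibly to 30, which is trapped as in step 16 to give 34.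

**Step 6.** The most likely failure is loss of stereochemical fidelity at the electron-rich benzylic carbon: the Lewis-acidic alane can open the epoxide to an ion pair, so that the alkynyl group enters partly from the face of the departing oxygen and the C3 epimer forms.

Fallback: the C2–C3 bond is made through a closed transition state instead of by substitution. The sequence sets out from 7 and 3 and comes back to the route at 18. Grignard reagent 7 and allyl bromide (CuI cat.) give 2-allyl-1,3,5-tris(benzyloxy)benzene F7 by allylic substitution. OsO4/NaIO4 cleaves F7 to [2,4,6-tris(benzyloxy)phenyl]acetaldehyde F8 under lutidine buffer. Alcohol 3 (or its unused enantiomer from step 2), B2pin2 and [Pd(MeCN)4](BF4)2 give the linear boronate 2-{(2E)-3-[3,4-bis(benzyloxy)phenyl]prop-2-en-1-yl}-4,4,5,5-tetramethyl-1,3,2-dioxaborolane F9 with the (E) double bond. Allylboration of F8 with F9 is catalysed by 3,3′-bis(2,4,6-triisopropylphenyl)-1,1′-binaphthyl-2,2′-diyl hydrogen phosphate, using the catalyst enantiomer that gives the (2S,3S) product. The chair (Zimmerman–Traxler) transition state of the (E)-boronate should give the anti alcohol (2S,3S)-3-[3,4-bis(benzyloxy)phenyl]-1-[2,4,6-tris(benzyloxy)phenyl]pent-4-en-2-ol F10 with both stereocentres set together. Benzylation of F10 (KN(SiMe3)2, BnBr) gives 1,3,5-tris(benzyloxy)-2-{(2S,3S)-2-(benzyloxy)-3-[3,4-bis(benzyloxy)phenyl]pent-4-en-1-yl}benzene F11 as in step 7. OsO4/NaIO4 turns F11 into (2S,3S)-3-(benzyloxy)-2-[3,4-bis(benzyloxy)phenyl]-4-[2,4,6-tris(benzyloxy)phenyl]butanal F12 by loss of the terminal carbon. The aldehyde F12 is used at once, because its α-aryl centre epimerises easily. Corey–Fuchs olefination (CBr4, PPh3) converts it into 1,3,5-tris(benzyloxy)-2-{(2S,3S)-2-(benzyloxy)-3-[3,4-bis(benzyloxy)phenyl]-5,5-dibromopent-4-en-1-yl}benzene F13 without base. Two equivalents of n-BuLi at −78 °C convert F13 into the lithium acetylide 18, which is oxygenated and silylated as in step 8.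

**Step 18.** The most likely failure is partial ionisation of the oxyphosphonium ion at the electron-rich benzylic C2, which would give the 2,3-trans epimer. This is favoured when the betaine is quenched by the unhindered C7 phenol, so that the C8a phenoxide is not the counter-ion at the moment of displacement; intermolecular O-alkylation at C7 is a lesser risk.

Fallback: the C7 oxygen stays silylated during the closure, so the C8a phenol is the only acidic site. The sequence sets out from 34 and comes back to the route at 36. HF·pyridine buffered with pyridine in THF at 0 °C should remove only the alkyl tert-butyldimethylsilyl ether and give 3-(benzyloxy)-2-{(2S,3R)-2-(benzyloxy)-3-[3,4-bis(benzyloxy)phenyl]-3-hydroxypropyl}-6-{(1R,2S)-2-(benzyloxy)-1-[3,4-bis(benzyloxy)phenyl]-3-[2,4,6-tris(benzyloxy)phenyl]propyl}-5-[(triisopropylsilyl)oxy]phenol F14 with the aryl silyl ether intact. Mitsunobu closure of F14 (PPh3, diisopropyl azodicarboxylate, toluene, low temperature) gives (2S,3S)-3,5-bis(benzyloxy)-2-[3,4-bis(benzyloxy)phenyl]-8-{(1R,2S)-2-(benzyloxy)-1-[3,4-bis(benzyloxy)phenyl]-3-[2,4,6-tris(benzyloxy)phenyl]propyl}-7-[(triisopropylsilyl)oxy]chromane F15 with inversion at C2. Bu4NF/AcOH then cleaves the aryl silyl ether of F15 to give 36.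

**Step 2.** The most likely failure is ionisation of the benzylic, allylic and electron-rich alcohol 3 at the Lewis-acidic titanium centre (1,3-transposition, loss of enantiopurity), or opening of the product epoxide by alkoxide on titanium. The terminal alkene also reacts slowly, which lengthens the exposure.

Fallback: resolution and epoxidation without a Lewis acid. The sequence sets out from 3 and comes back to the route at 21. Candida antarctica lipase B and vinyl acetate acylate the (R)-alcohol to (R)-1-[3,4-bis(benzyloxy)phenyl]prop-2-en-1-yl acetate F17 and leave (S)-1-[3,4-bis(benzyloxy)phenyl]prop-2-en-1-ol F16 unchanged. The acetate F17 is separated by chromatography. Silylation of F16 (t-BuMe2SiCl, imidazole) gives tert-butyl{[(1S)-1-[3,4-bis(benzyloxy)phenyl]prop-2-en-1-yl]oxy}dimethylsilane F18 as a single enantiomer. Buffered m-chloroperbenzoic acid (NaHCO3) epoxidises F18 to 21 together with its oxirane epimer tert-butyl{(R)-[3,4-bis(benzyloxy)phenyl][(2R)-oxiran-2-yl]methoxy}dimethylsilane F19 in a mixture. Jacobsen hydrolytic kinetic resolution with (salen)Co(OAc) (trivalent cobalt) and water, with the catalyst enantiomer that hydrolyses the (2R)-oxirane, turns F19 into (2R,3R)-3-[3,4-bis(benzyloxy)phenyl]-3-{[tert-butyl(dimethyl)silyl]oxy}propane-1,2-diol F20 and leaves 21. The polar diol F20 is removed by chromatography. Where 4 is needed for step 4, 21 is desilylated with Bu4NF/AcOH.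

## Further compounds

F1 | step 16 | (4S,5R)-4-(benzyloxy)-5-[3,4-bis(benzyloxy)phenyl]-5-{[tert-butyl(dimethyl)silyl]oxy}pentan-1-ol | CC(C)(C)[Si](C)(C)O[C@H](c1ccc(OCc2ccccc2)c(OCc2ccccc2)c1)[C@@H](OCc1ccccc1)CCCO
F2 | step 16 | (4S,5R)-4-(benzyloxy)-5-[3,4-bis(benzyloxy)phenyl]-5-{[tert-butyl(dimethyl)silyl]oxy}pentanoic acid | CC(C)(C)[Si](C)(C)O[C@H](c1ccc(OCc2ccccc2)c(OCc2ccccc2)c1)[C@@H](OCc1ccccc1)CCC(O)=O
F3 | step 16 | (4S,5R)-4-(benzyloxy)-5-[3,4-bis(benzyloxy)phenyl]-5-{[tert-butyl(dimethyl)silyl]oxy}pentanoyl chloride | CC(C)(C)[Si](C)(C)O[C@H](c1ccc(OCc2ccccc2)c(OCc2ccccc2)c1)[C@@H](OCc1ccccc1)CCC(Cl)=O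
F4 | step 16 | (benzyloxy)ethyne | C#COCc1ccccc1
F5 | step 16 | (4S,5R)-4-(benzyloxy)-5-[3,4-bis(benzyloxy)phenyl]-5-{[tert-butyl(dimethyl)silyl]oxy}pent-1-en-1-one (alkylketene) | CC(C)(C)[Si](C)(C)O[C@H](c1ccc(OCc2ccccc2)c(OCc2ccccc2)c1)[C@@H](OCc1ccccc1)CC=C=O
F6 | step 16 | 3-(benzyloxy)-4-{(2S,3R)-2-(benzyloxy)-3-[3,4-bis(benzyloxy)phenyl]-3-{[tert-butyl(dimethyl)silyl]oxy}propyl}cyclobut-2-en-1-one (either C4 epimer) | CC(C)(C)[Si](C)(C)O[C@H](c1ccc(OCc2ccccc2)c(OCc2ccccc2)c1)[C@@H](OCc1ccccc1)CC1C(=O)C=C1OCc1ccccc1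
F7 | step 6 | 2-allyl-1,3,5-tris(benzyloxy)benzene | C=CCc1c(OCc2ccccc2)cc(OCc2ccccc2)cc1OCc1ccccc1
F8 | step 6 | [2,4,6-tris(benzyloxy)phenyl]acetaldehyde | O=CCc1c(OCc2ccccc2)cc(OCc2ccccc2)cc1OCc1ccccc1
F9 | step 6 | 2-{(2E)-3-[3,4-bis(benzyloxy)phenyl]prop-2-en-1-yl}-4,4,5,5-tetramethyl-1,3,2-dioxaborolane | CC1(C)OB(C/C=C/c2ccc(OCc3ccccc3)c(OCc3ccccc3)c2)OC1(C)C
F10 | step 6 | (2S,3S)-3-[3,4-bis(benzyloxy)phenyl]-1-[2,4,6-tris(benzyloxy)phenyl]pent-4-en-2-ol | O(Cc1ccccc1)c1cc(OCc2ccccc2)c(C[C@H](O)[C@H](c2ccc(OCc3ccccc3)c(OCc3ccccc3)c2)C=C)c(OCc2ccccc2)c1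
F11 | step 6 | 1,3,5-tris(benzyloxy)-2-{(2S,3S)-2-(benzyloxy)-3-[3,4-bis(benzyloxy)phenyl]pent-4-en-1-yl}benzene | O(Cc1ccccc1)c1cc(OCc2ccccc2)c(C[C@H](OCc2ccccc2)[C@H](c2ccc(OCc3ccccc3)c(OCc3ccccc3)c2)C=C)c(OCc2ccccc2)c1
F12 | step 6 | (2S,3S)-3-(benzyloxy)-2-[3,4-bis(benzyloxy)phenyl]-4-[2,4,6-tris(benzyloxy)phenyl]butanal | O(Cc1ccccc1)c1cc(OCc2ccccc2)c(C[C@H](OCc2ccccc2)[C@H](c2ccc(OCc3ccccc3)c(OCc3ccccc3)c2)C=O)c(OCc2ccccc2)c1
F13 | step 6 | 1,3,5-tris(benzyloxy)-2-{(2S,3S)-2-(benzyloxy)-3-[3,4-bis(benzyloxy)phenyl]-5,5-dibromopent-4-en-1-yl}benzene | O(Cc1ccccc1)c1cc(OCc2ccccc2)c(C[C@H](OCc2ccccc2)[C@H](c2ccc(OCc3ccccc3)c(OCc3ccccc3)c2)C=C(Br)Br)c(OCc2ccccc2)c1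
F14 | step 18 | 3-(benzyloxy)-2-{(2S,3R)-2-(benzyloxy)-3-[3,4-bis(benzyloxy)phenyl]-3-hydroxypropyl}-6-{(1R,2S)-2-(benzyloxy)-1-[3,4-bis(benzyloxy)phenyl]-3-[2,4,6-tris(benzyloxy)phenyl]propyl}-5-[(triisopropylsilyl)oxy]phenol | O(Cc1ccccc1)c1cc(OCc2ccccc2)c(C[C@H](OCc2ccccc2)[C@H](c2ccc(OCc3ccccc3)c(OCc3ccccc3)c2)c2c(O[Si](C(C)C)(C(C)C)C(C)C)cc(OCc3ccccc3)c(C[C@H](OCc3ccccc3)[C@H](O)c3ccc(OCc4ccccc4)c(OCc4ccccc4)c3)c2O)c(OCc2ccccc2)c1
F15 | step 18 | (2S,3S)-3,5-bis(benzyloxy)-2-[3,4-bis(benzyloxy)phenyl]-8-{(1R,2S)-2-(benzyloxy)-1-[3,4-bis(benzyloxy)phenyl]-3-[2,4,6-tris(benzyloxy)phenyl]propyl}-7-[(triisopropylsilyl)oxy]chromane | O(Cc1ccccc1)c1cc(OCc2ccccc2)c(C[C@H](OCc2ccccc2)[C@H](c2ccc(OCc3ccccc3)c(OCc3ccccc3)c2)c2c(O[Si](C(C)C)(C(C)C)C(C)C)cc(OCc3ccccc3)c3c2O[C@@H](c2ccc(OCc4ccccc4)c(OCc4ccccc4)c2)[C@@H](OCc2ccccc2)C3)c(OCc2ccccc2)c1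
F16 | step 2 | (S)-1-[3,4-bis(benzyloxy)phenyl]prop-2-en-1-ol | C=C[C@H](O)c1ccc(OCc2ccccc2)c(OCc2ccccc2)c1
F17 | step 2 | (R)-1-[3,4-bis(benzyloxy)phenyl]prop-2-en-1-yl acetate | C=C[C@@H](OC(C)=O)c1ccc(OCc2ccccc2)c(OCc2ccccc2)c1
F18 | step 2 | tert-butyl{[(1S)-1-[3,4-bis(benzyloxy)phenyl]prop-2-en-1-yl]oxy}dimethylsilane | C=C[C@H](O[Si](C)(C)C(C)(C)C)c1ccc(OCc2ccccc2)c(OCc2ccccc2)c1
F19 | step 2 | tert-butyl{(R)-[3,4-bis(benzyloxy)phenyl][(2R)-oxiran-2-yl]methoxy}dimethylsilane | CC(C)(C)[Si](C)(C)O[C@H](c1ccc(OCc2ccccc2)c(OCc2ccccc2)c1)[C@H]1CO1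
F20 | step 2 | (2R,3R)-3-[3,4-bis(benzyloxy)phenyl]-3-{[tert-butyl(dimethyl)silyl]oxy}propane-1,2-diol | CC(C)(C)[Si](C)(C)O[C@H](c1ccc(OCc2ccccc2)c(OCc2ccccc2)c1)[C@H](O)CO
A1 | alternative 1 | undeca-O-benzyl derivative of 37 | O(Cc1ccccc1)c1cc(OCc2ccccc2)c(C[C@H](OCc2ccccc2)[C@H](c2ccc(OCc3ccccc3)c(OCc3ccccc3)c2)c2c(OCc3ccccc3)cc(OCc3ccccc3)c3c2O[C@@H](c2ccc(OCc4ccccc4)c(OCc4ccccc4)c2)[C@@H](OCc2ccccc2)C3)c(OCc2ccccc2)c1
A2 | alternative 1 | (1S,2S)-2-(benzyloxy)-1-[3,4-bis(benzyloxy)phenyl]-3-{4,6-bis(benzyloxy)-2-bromo-3-[(1R,2S)-2-(benzyloxy)-1-[3,4-bis(benzyloxy)phenyl]-3-[2,4,6-tris(benzyloxy)phenyl]propyl]phenyl}propan-1-ol | O(Cc1ccccc1)c1cc(OCc2ccccc2)c(C[C@H](OCc2ccccc2)[C@H](c2ccc(OCc3ccccc3)c(OCc3ccccc3)c2)c2c(OCc3ccccc3)cc(OCc3ccccc3)c(C[C@H](OCc3ccccc3)[C@@H](O)c3ccc(OCc4ccccc4)c(OCc4ccccc4)c3)c2Br)c(OCc2ccccc2)c1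
A3 | alternative 2 | deca-O-benzyl derivative of 37 with free C3 hydroxyl | O(Cc1ccccc1)c1cc(OCc2ccccc2)c(C[C@H](OCc2ccccc2)[C@H](c2ccc(OCc3ccccc3)c(OCc3ccccc3)c2)c2c(OCc3ccccc3)cc(OCc3ccccc3)c3c2O[C@@H](c2ccc(OCc4ccccc4)c(OCc4ccccc4)c2)[C@@H](O)C3)c(OCc2ccccc2)c1
A4 | alternative 2 | (S)-[3,4-bis(benzyloxy)phenyl][(2S)-oxiran-2-yl]methyl 3,5-bis(benzyloxy)-2-{(1R,2S)-2-(benzyloxy)-1-[3,4-bis(benzyloxy)phenyl]-3-[2,4,6-tris(benzyloxy)phenyl]propyl}phenyl ether | O(Cc1ccccc1)c1cc(OCc2ccccc2)c(C[C@H](OCc2ccccc2)[C@H](c2ccc(OCc3ccccc3)c(OCc3ccccc3)c2)c2c(OCc3ccccc3)cc(OCc3ccccc3)cc2O[C@@H](c2ccc(OCc3ccccc3)c(OCc3ccccc3)c2)[C@@H]2CO2)c(OCc2ccccc2)c1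
A5 | alternative 3 | deca-O-benzyl derivative of 37 as its 3-O-acetate | O(Cc1ccccc1)c1cc(OCc2ccccc2)c(C[C@H](OCc2ccccc2)[C@H](c2ccc(OCc3ccccc3)c(OCc3ccccc3)c2)c2c(OCc3ccccc3)cc(OCc3ccccc3)c3c2O[C@@H](c2ccc(OCc4ccccc4)c(OCc4ccccc4)c2)[C@@H](OC(C)=O)C3)c(OCc2ccccc2)c1
A6 | alternative 3 | 3,5-bis(benzyloxy)-2-(hydroxymethyl)-6-{(1R,2S)-2-(benzyloxy)-1-[3,4-bis(benzyloxy)phenyl]-3-[2,4,6-tris(benzyloxy)phenyl]propyl}phenol | O(Cc1ccccc1)c1cc(OCc2ccccc2)c(C[C@H](OCc2ccccc2)[C@H](c2ccc(OCc3ccccc3)c(OCc3ccccc3)c2)c2c(OCc3ccccc3)cc(OCc3ccccc3)c(CO)c2O)c(OCc2ccccc2)c1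
A7 | alternative 3 | (Z)-2-[3,4-bis(benzyloxy)phenyl]ethenyl acetate | CC(=O)O/C=C\c1ccc(OCc2ccccc2)c(OCc2ccccc2)c1
A8 | alternative 3 | 3,5-bis(benzyloxy)-6-methylidene-2-{(1R,2S)-2-(benzyloxy)-1-[3,4-bis(benzyloxy)phenyl]-3-[2,4,6-tris(benzyloxy)phenyl]propyl}cyclohexa-2,4-dien-1-one (ortho-quinone methide) | O(Cc1ccccc1)c1cc(OCc2ccccc2)c(C[C@H](OCc2ccccc2)[C@H](c2ccc(OCc3ccccc3)c(OCc3ccccc3)c2)C2=C(OCc3ccccc3)C=C(OCc3ccccc3)C(=C)C2=O)c(OCc2ccccc2)c1
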